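**Plan**
- Briarane numbering is used: ten-membered ring C1–C10, ring A C1/C10–C14, lactone C7–O–C19(=O)–C17(C18)–C8, epoxide C11/C20, C16 on C5. Retrosynthetic cuts, in order: C8–C17 (lactone, from a C7 2-bromopropanoate and a C8 ketone); the C3=C4 and C5=C6 π bonds (back to two enol ethers); C4–C5 with reconnection of C2–C7 (oxy-Cope transform); C6–C7 and C2–C3 (alkenyl additions); C2–C7 (pinacol); C9–C10 and C1–C15 (cuprate–aldol); C1–C2 (carbonylation).
- Feature that allows the key step: the oxygen-bearing carbons C2 and C7 lie 1,6 to each other across the ten-membered ring and bracket the C3=C4–C5=C6 diene. This is the pattern left by a [3,3] ring expansion of a cyclohexane-1,2-diol that carries one alkenyl group on each carbinol carbon.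
- Forward order: ring A from the bromobenzene cis-dihydrodiol; substituents at C1/C10 by conjugate addition–aldol; six-membered ring B (C1, C2, C7, C8, C9, C10) by pinacol closure; enlargement of ring B to the ten-membered ring; diene; epoxide; γ-lactone last.
- Stereochemistry: C13/C14 from the enzymatic diol; C1 by cuprate addition anti to O14; C10/C9 by a matched titanium aldol with an (R)-glyceraldehyde derivative whose own centre (C8) is temporary; C11 by equatorial peracid attack; C7 and C2 by Luche reduction (Felkin control from C8, shielding by C15); C8/C17 by a samarium-bridged Reformatsky closure.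

Key step: step 21

Remark: β is the face of the C15 methyl group, α the face of the C13/C14 oxygens; C8 is carried as a PMB-protected carbinol (latent ketone) so that no C8 oxidation is needed after the ring expansion.
Assumption: the lipase desymmetrisation of step 8 is taken to follow the sense known for 2-O-benzylglycerol (acetylation of the pro-S hydroxymethyl group).

**Route**

Step 1
Reactants: 1 (1S,2S)-3-bromocyclohexa-3,5-diene-1,2-diol
Product: 2 (3aS,7aS)-4-bromo-2,2-dimethyl-3a,7a-dihydro-1,3-benzodioxole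
Conditions: 2,2-dimethoxypropane, p-TsOH (cat.), acetone, 0 °C; used at once
Reagents that add atoms: 2,2-dimethoxypropane (COC(C)(C)OC)
Why: Acid-catalysed transacetalisation (acetonide formation) of the cis-diol leaves C13 and C14 untouched and gives a diene that is used immediately to outrun its Diels–Alder dimerisation.

Step 2
Reactants: 2 bromodiene acetonide
Product: 3 bromohydrin (11α-OH, 12β-Br)
Conditions: NBS, THF–H2O (4:1), 0 °C
Reagents that add atoms: N-bromosuccinimide (O=C1CCC(=O)N1Br); water (O)
Why: Electrophilic bromohydrin formation, in which the bromonium ion forms on the electron-richer unbrominated alkene anti to the acetonide and water opens it at the allylic carbon C11, giving the trans product with 11α-OH and 12β-Br.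

Step 3
Reactants: 3 bromohydrin
Product: 4 allylic alcohol with intact vinyl bromide (C12 = CH2)
Conditions: Bu3SnH (1.05 equiv), AIBN (cat.), benzene, 80 °C
Reagents that add atoms: none
Why: Radical chain dehalogenation removes the secondary alkyl bromide, which is abstracted far faster than the sp2 C–Br bond, so the vinyl bromide survives.

Step 4
Reactants: 4 bromo allylic alcohol
Product: 5 methyl ester (C2 installed on C1)
Conditions: Pd(OAc)2, dppp (cat.), CO (1 atm), Et3N, MeOH–DMF, 70 °C
Reagents that add atoms: carbon monoxide ([C-]#[O+]); methanol (CO)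
Why: Palladium-catalysed methoxycarbonylation (Heck carbonylation) of the vinyl bromide brings in C2 at the ester level, and it precedes oxidation because a β-bromo enone would undergo addition–elimination with methanol.

Step 5
Reactants: 5 hydroxy ester
Product: 6 ring-A enone ester (C11=O, C10=C1–CO2Me)
Conditions: Dess–Martin periodinane, NaHCO3, CH2Cl2, 0 °C to rt
Reagents that add atoms: none
Why: Dess–Martin oxidation of the allylic alcohol under buffered, amine-free conditions gives the doubly activated enone without β-elimination of the C13 oxygen.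

Step 6
Reactants: 7 cis-2-phenyl-1,3-dioxan-5-ol
Product: 8 cis-5-[(4-methoxybenzyl)oxy]-2-phenyl-1,3-dioxane
Conditions: NaH, PMBCl, Bu4NI (cat.), DMF, 0 °C to rt
Reagents that add atoms: 4-methoxybenzyl chloride (COc1ccc(CCl)cc1)
Why: Williamson etherification of the secondary alkoxide places the PMB group on the oxygen that becomes O8.

Step 7
Reactants: 8 PMB ether of benzylideneglycerol
Product: 9 2-[(4-methoxybenzyl)oxy]propane-1,3-diol
Conditions: 80% aq. AcOH, 40 °C
Reagents that add atoms: none
Why: Mild acid hydrolysis cleaves the benzylidene acetal while the PMB ether, which needs oxidative or strongly acidic cleavage, is retained.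

Step 8
Reactants: 9 prochiral diol
Product: 10 (S)-3-hydroxy-2-[(4-methoxybenzyl)oxy]propyl acetate
Conditions: lipase PS (Pseudomonas cepacia), vinyl acetate, t-BuOMe, 25 °C
Reagents that add atoms: vinyl acetate (C=COC(C)=O)
Why: Lipase-catalysed enantiotopos-selective transesterification with an enol ester as irreversible acyl donor acetylates one hydroxymethyl group and thereby creates the C8 stereocentre.

Step 9
Reactants: 10 (S)-monoacetate
Product: 11 (R)-2-[(4-methoxybenzyl)oxy]-3-oxopropyl acetate
Conditions: Dess–Martin periodinane, NaHCO3, CH2Cl2, 0 °C; used crude and cold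
Reagents that add atoms: none
Why: Dess–Martin oxidation gives the configurationally labile α-alkoxy aldehyde under neutral conditions, so that C8 should not epimerise before use.

Step 10
Reactants: 6 ring-A enone ester; 11 (R)-aldehyde
Product: 14 ring-A aldol (1β-CH3, 1α-CO2Me, 10α-H, 9S-OH, 8R-OPMB), via lithium enolate 12 (not isolated), via titanium enolate 13 (not isolated)
Conditions: Me2CuLi (from MeLi, CuI), Et2O, −78 °C; ClTi(Oi-Pr)3, −78 to −50 °C; then 11, −78 °C; aq. NH4Cl
Reagents that add atoms: lithium dimethylcuprate ([Li+].C[Cu-]C)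
Why: In this three-component Michael–aldol sequence the Gilman reagent adds to C1 (β to the ketone) anti to the C14–O bond, which makes C1 quaternary with CH3 β, and the derived tri(isopropoxy)titanium enolate then adds to the Felkin face of 11 from the β face of C10 (anti to the pseudo-axial ester and to O14) with the syn simple selectivity typical of titanium enolates, a matched combination that should fix 10α-H and 9S.

Step 11
Reactants: 14 aldol
Product: 15 9-O-triethylsilyl ether
Conditions: TESOTf, 2,6-lutidine, CH2Cl2, −78 °C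
Reagents that add atoms: triethylsilyl trifluoromethanesulfonate (CC[Si](CC)(CC)OS(=O)(=O)C(F)(F)F)
Why: Silylation with the triflate and a hindered base caps the C9 carbinol at low temperature before retro-aldol cleavage or lactonisation onto the C2 ester can occur, and TES is chosen because it must later fall together with the acetonide under mild acid.

Step 12
Reactants: 15 β-silyloxy ketone
Product: 16 11(20)-methylene compound
Conditions: Zn, CH2Br2, TiCl4, THF–CH2Cl2, 0 °C to rt
Reagents that add atoms: dibromomethane (BrCBr)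
Why: Takai–Lombardo methylenation uses a non-basic gem-dimetallic reagent that converts the hindered, epimerisable ketone into the exocyclic alkene C11=C20 without touching the two esters or the C10 centre.

Step 13
Reactants: 16 methylene diester
Product: 17 diol (C2H2OH on C1, C7H2OH)
Conditions: DIBAL-H (excess), CH2Cl2, −78 to 0 °C; Rochelle salt
Reagents that add atoms: none
Why: DIBAL-H reduces the neopentylic methyl ester to the primary alcohol and cleaves the acetate in the same operation, while silyl ether, PMB ether and acetonide are inert.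

Step 14
Reactants: 17 diol
Product: 18 1,6-dialdehyde (C2HO, C7HO)
Conditions: Dess–Martin periodinane, NaHCO3, CH2Cl2, 0 °C to rt
Reagents that add atoms: none
Why: Double Dess–Martin oxidation gives the dialdehyde in a neutral medium in which the non-enolisable C2 aldehyde and the α-alkoxy centre C8 are both safe.

Step 15
Reactants: 18 dialdehyde
Product: 19 trans-decalin 2α,7α-diol (ring B closed)
Conditions: SmI2 (2.5 equiv), THF, −78 °C to rt
Reagents that add atoms: none
Why: Samarium diiodide-mediated pinacol cyclisation (ketyl–carbonyl coupling, 6-exo) forms C2–C7, the chelated samarium bis-alkoxide giving the cis-diol with O7 anti to the C8 ether, and both carbinol centres are oxidised next so their configuration is of no consequence.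

Step 16
Reactants: 19 decalin diol
Product: 20 trans-decalin 2,7-dione
Conditions: Dess–Martin periodinane, NaHCO3, CH2Cl2, rt
Reagents that add atoms: none
Why: Dess–Martin oxidation of the vicinal diol gives the 1,2-dione without C–C cleavage, C2 cannot enolise, and the amine-free medium avoids enolisation toward C8 and loss of the C9 silyloxy group.

Step 17
Reactants: 21 prop-2-yn-1-ol
Product: 22 tert-butyl(diphenyl)(prop-2-yn-1-yloxy)silane
Conditions: TBDPSCl, imidazole, CH2Cl2, 0 °C to rt
Reagents that add atoms: tert-butyl(chloro)diphenylsilane (CC(C)(C)[Si](Cl)(c1ccccc1)c1ccccc1)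
Why: Imidazole-mediated silylation installs the O16 protecting group that has to outlast base, aqueous acid and DDQ until the last step.

Step 18
Reactants: 22 silyl propargyl ether
Product: 24 (E)-tert-butyl[(3-iodoprop-2-en-1-yl)oxy]diphenylsilane, via alkenylzirconocene chloride 23 (not isolated)
Conditions: Cp2Zr(H)Cl, THF, rt; then I2, 0 °C
Reagents that add atoms: iodine (II)
Why: Schwartz hydrozirconation adds Zr–H syn with zirconium on the terminal carbon and iodinolysis proceeds with retention, so only the E-iodoalkene should form.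

Step 19
Reactants: 20 2,7-dione; 24 (E)-vinyl iodide
Product: 27 7β-hydroxy-7α-alkenyl 2-ketone, via alkenyllithium 25 (not isolated), via alkenylcerium dichloride 26 (not isolated)
Conditions: 24, t-BuLi (2 equiv), Et2O, −78 °C; CeCl3, THF, −78 °C; then 20, −78 °C; aq. NH4Cl
Reagents that add atoms: none
Why: After iodine–lithium exchange and transmetalation, the weakly basic organocerium reagent adds 1,2 to the C7 carbonyl, the less hindered one because C2 is flanked by quaternary C1, along the equatorial α trajectory since the axial β face is closed by the syn-axial C15 methyl and the 9β-silyloxy group, giving the axial 7β-hydroxyl.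

Step 20
Reactants: 27 hydroxy ketone; 28 vinylmagnesium bromide
Product: 30 trans-decalin 2α,7β-diol with 2β-vinyl and 7α-alkenyl groups, via vinylcerium dichloride 29 (not isolated)
Conditions: 28 (3 equiv), CeCl3, THF, −78 to 0 °C; aq. NH4Cl
Reagents that add atoms: none
Why: Organocerium 1,2-addition brings the smallest alkenyl group to the very hindered C2 ketone, and the reagent is expected to be delivered from the β face on which the neighbouring C7 alkoxide sits (equatorial path, the axial α path being opposed by the syn-axial C8–H and C10–H), giving the axial 2α-hydroxyl and hence both alkenyl groups equatorial.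

Step 21
Reactants: 30 dialkenyl diol
Product: 33 ten-membered 2,7-bis(trimethylsilyl enol ether), via dipotassium dialkoxide 31 (not isolated), via dipotassium bis-enolate 32 (not isolated)
Conditions: KH (3 equiv), 18-crown-6, THF, 0 °C to rt; then TMSCl–Et3N, −78 °C
Reagents that add atoms: chlorotrimethylsilane (C[Si](C)(C)Cl)
Why: Double deprotonation gives the dipotassium 1,2-dialkoxide, whose 1,5-diene C4=C3–C2–C7–C6=C5 undergoes a [3,3]-sigmatropic shift through a chair array with both alkenyl groups equatorial on ring B, so that the congested C2–C7 bond breaks, C4–C5 forms and the charge ends in the enolates C2=C3 and C6=C7. The closest known reaction is the anionic oxy-Cope rearrangement of 1,2-dialkenylcyclohexane-1,2-diols to cyclodecane-1,6-dione bis-enolates. The ten-membered ring arises by four-carbon expansion of ring B through this six-centre transition state and not by an end-to-end cyclisation, so no exo or endo mode applies. The only new stereocentre, C5, is set by the chair with the E-CH2OTBDPS group equatorial (ring-E enol ethers) and is erased in the next step. The step needs regiospecific enolates toward C3 and C6 and their survival: the first is inherent in the sigmatropic topology, the second is secured by silylating the bis-enolate in situ at −78 °C before it can equilibrate toward C8 and expel the C9 silyloxy group. A minor cis-diol from step 20 would react through a boat to the same constitution, so the step is tolerant of the diol ratio.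

Step 22
Reactants: 33 bis(silyl enol ether)
Product: 34 ten-membered (3Z,5E)-3,5-diene-2,7-dione
Conditions: Pd(OAc)2 (2.2 equiv), MeCN, rt
Reagents that add atoms: none
Why: In this twofold Saegusa–Ito oxidation each enol ether gives a palladium enolate at C3 or C6 that eliminates β-hydride toward C4 or C5, the only positions with β-hydrogens, and the conjugated dienedione should settle in the ring-cis geometry preferred by a ten-membered ring, with reversible Pd–H re-addition as the equilibration path.

Step 23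
Reactants: 34 dienedione
Product: 35 9β,13α,14α-triol
Conditions: 1 M aq. HCl–THF (1:3), rt
Reagents that add atoms: none
Why: Aqueous acid hydrolyses the acetonide and the TES ether together while the primary TBDPS ether and the PMB ether are stable, and it is run at the dione stage because no ionisable dienyl carbinol is present yet.

Step 24
Reactants: 35 triol
Product: 36 9β,13α,14α-triacetate
Conditions: Ac2O, pyridine, DMAP (cat.), CH2Cl2, 0 °C to rt
Reagents that add atoms: acetic anhydride (CC(=O)OC(C)=O)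
Why: DMAP-catalysed acetylation esterifies the three secondary hydroxyls, and it is kept cold so that the β-acetoxy ketone spanning C9 and C7 does not eliminate.

Step 25
Reactants: 36 triacetate
Product: 37 (11R)-11,20-epoxide (oxygen α)
Conditions: m-CPBA, NaHCO3, CH2Cl2, 0 °C
Reagents that add atoms: m-chloroperoxybenzoic acid (OOC(=O)c1cccc(Cl)c1)
Why: In this Prilezhaev epoxidation the peracid selects the isolated 1,1-disubstituted alkene because the diene is deactivated by two carbonyl groups, and it attacks along the equatorial α trajectory since the axial β face of C11 is blocked by the syn-axial C15 methyl.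

Step 26
Reactants: 37 epoxy dienedione
Product: 38 2β,7α-diol
Conditions: NaBH4, CeCl3·7H2O, MeOH–THF, −78 °C
Reagents that add atoms: none
Why: Luche 1,2-reduction of both enone carbonyls should add hydride at C7 in the Felkin–Anh sense with respect to the C8 PMB ether (7,8-syn, 7α-OH) and at C2 on the α face opposite the C15 methyl of quaternary C1 (2β-OH), while acetates and epoxide are inert at −78 °C.

Step 27
Reactants: 38 diol; 39 (±)-2-bromopropanoic acid
Product: 40 7-O-(2-bromopropanoyl) ester with free 2β-OH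
Conditions: 39 (1.1 equiv), DCC, DMAP (cat.), CH2Cl2, −20 °C
Reagents that add atoms: none
Why: Steglich esterification should acylate the C7 carbinol selectively because the C2 carbinol is neopentylic (next to quaternary C1) and reacts far more slowly.

Step 28
Reactants: 40 mono-ester
Product: 41 2β-acetate
Conditions: Ac2O, pyridine, DMAP, CH2Cl2, rt
Reagents that add atoms: acetic anhydride (CC(=O)OC(C)=O)
Why: DMAP-catalysed acetylation caps the remaining hindered dienyl alcohol, which also shields it from the two oxidants used next.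

Step 29
Reactants: 41 PMB ether
Product: 42 8β-alcohol
Conditions: DDQ, CH2Cl2–pH 7 buffer, 0 °C
Reagents that add atoms: none
Why: Oxidative PMB cleavage with DDQ frees O8 under neutral conditions, so that the epoxide does not open and the flanking acyl groups do not migrate.

Step 30
Reactants: 42 alcohol
Product: 43 8-ketone
Conditions: Dess–Martin periodinane, NaHCO3, CH2Cl2, 0 °C
Reagents that add atoms: none
Why: Dess–Martin oxidation converts the secondary alcohol into the C8 ketone without base, so the acidic C7–H between ketone, ester oxygen and diene is not disturbed.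

Step 31
Reactants: 43 α-(2-bromopropanoyloxy) ketone
Product: 45 γ-lactone, 16-O-TBDPS ether of the target, via samarium enolate 44 (not isolated)
Conditions: SmI2 (2.2 equiv), THF, −78 °C; then aq. NH4Cl
Reagents that add atoms: none
Why: In this samarium diiodide-mediated intramolecular Reformatsky reaction, reduction of the C–Br bond gives a samarium(III) ester enolate that adds to the adjacent ketone (5-exo closure, bond C8–C17) through a samarium-bridged transition state that places O8 and the C18 methyl cis (Z-enolate) and, with C6–C7 and C8–C9 antiperiplanar in the ring, attacks the ketone face that leaves 8-OH α, while reductive enolate generation avoids deprotonation at C7.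

Step 32
Reactants: 45 silyl ether
Product: 46 CNP0317528.1
Conditions: HF·pyridine, pyridine, THF, 0 °C to rt
Reagents that add atoms: none
Why: Buffered fluoride-mediated desilylation cleaves the primary TBDPS ether and releases the C16 alcohol without acyl migration, the tertiary 8-OH having never been protected.

**Compound list**

1 | (1S,2S)-3-bromocyclohexa-3,5-diene-1,2-diol | BrC1=CC=C[C@H](O)[C@@H]1O | starting material
2 | (3aS,7aS)-4-bromo-2,2-dimethyl-3a,7a-dihydro-1,3-benzodioxole | CC1(C)O[C@H]2C=CC=C(Br)[C@H]2O1 | intermediate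
3 | 4,7-dibromo-2,2-dimethyl-3a,6,7,7a-tetrahydro-1,3-benzodioxol-6-ol; 6-OH cis and 7-Br trans to the dioxolane oxygens (11α-OH, 12β-Br) | CC1(C)O[C@H]2[C@H](Br)[C@@H](O)C=C(Br)[C@H]2O1 | intermediate
4 | 4-bromo-2,2-dimethyl-3a,6,7,7a-tetrahydro-1,3-benzodioxol-6-ol; 6-OH cis to the dioxolane oxygens | CC1(C)O[C@H]2C[C@@H](O)C=C(Br)[C@H]2O1 | intermediate
5 | methyl 6-hydroxy-2,2-dimethyl-3a,6,7,7a-tetrahydro-1,3-benzodioxole-4-carboxylate; 6-OH cis to the dioxolane oxygens | CC1(C)O[C@H]2C[C@@H](O)C=C(C(=O)OC)[C@H]2O1 | intermediate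
6 | methyl 2,2-dimethyl-6-oxo-3a,6,7,7a-tetrahydro-1,3-benzodioxole-4-carboxylate (ring-A enone: C11=O, C10=C1, ester carbon = C2, 13α,14α-acetonide) | CC1(C)O[C@H]2CC(=O)C=C(C(=O)OC)[C@H]2O1 | intermediate
7 | cis-2-phenyl-1,3-dioxan-5-ol (cis-1,3-O-benzylideneglycerol) | O[C@H]1CO[C@@H](c2ccccc2)OC1 | starting material
8 | cis-5-[(4-methoxybenzyl)oxy]-2-phenyl-1,3-dioxane | COc1ccc(CO[C@H]2CO[C@@H](c3ccccc3)OC2)cc1 | intermediate
9 | 2-[(4-methoxybenzyl)oxy]propane-1,3-diol | OCC(CO)OCc1ccc(OC)cc1 | intermediate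
10 | (S)-3-hydroxy-2-[(4-methoxybenzyl)oxy]propyl acetate | OC[C@H](OCc1ccc(OC)cc1)COC(C)=O | intermediate
11 | (R)-2-[(4-methoxybenzyl)oxy]-3-oxopropyl acetate | O=C[C@H](OCc1ccc(OC)cc1)COC(C)=O | intermediate
12 | lithium enolate (C10=C11–OLi) of the 1β-methyl-1α-methoxycarbonyl ring-A ketone (not isolated) | CC1(C)O[C@H]2CC(O[Li])=C[C@@](C)(C(=O)OC)[C@H]2O1 | intermediate
13 | tri(isopropoxy)titanium enolate corresponding to 12 (not isolated) | CC1(C)O[C@H]2CC(O[Ti](OC(C)C)(OC(C)C)OC(C)C)=C[C@@](C)(C(=O)OC)[C@H]2O1 | intermediate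
14 | ring-A aldol: C11 ketone; C1 with β-CH3 and α-CO2CH3; C10 with α-H and β side chain C9H(OH)–C8H(OPMB)–C7H2OAc (9S, 8R); 13α,14α-acetonide | CC1(C)O[C@H]2CC(=O)[C@H]([C@H](O)[C@H](OCc3ccc(OC)cc3)COC(C)=O)[C@@](C)(C(=O)OC)[C@H]2O1 | intermediate
15 | 9-O-triethylsilyl ether of 14 | CC1(C)O[C@H]2CC(=O)[C@H]([C@H](O[Si](CC)(CC)CC)[C@H](OCc3ccc(OC)cc3)COC(C)=O)[C@@](C)(C(=O)OC)[C@H]2O1 | intermediate
16 | 11(20)-methylene analogue of 15 (C11=CH2) | CC1(C)O[C@H]2CC(=C)[C@H]([C@H](O[Si](CC)(CC)CC)[C@H](OCc3ccc(OC)cc3)COC(C)=O)[C@@](C)(C(=O)OC)[C@H]2O1 | intermediate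
17 | diol from 16: C2H2OH on C1 and C7H2OH at the chain end | CC1(C)O[C@H]2CC(=C)[C@H]([C@H](O[Si](CC)(CC)CC)[C@H](OCc3ccc(OC)cc3)CO)[C@@](C)(CO)[C@H]2O1 | intermediate
18 | dialdehyde from 17: C2HO on C1 and C7HO at the chain end | CC1(C)O[C@H]2CC(=C)[C@H]([C@H](O[Si](CC)(CC)CC)[C@H](OCc3ccc(OC)cc3)C=O)[C@@](C)(C=O)[C@H]2O1 | intermediate
19 | trans-decalin diol: ring B = C1–C2–C7–C8–C9–C10; 2α-OH, 7α-OH, 8β-OPMB, 9β-OTES; 15β-CH3, 10α-H, 11=CH2, 13α,14α-acetonide | CC1(C)O[C@H]2CC(=C)[C@@H]3[C@H](O[Si](CC)(CC)CC)[C@H](OCc4ccc(OC)cc4)[C@@H](O)[C@@H](O)[C@@]3(C)[C@H]2O1 | intermediate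
20 | trans-decalin 2,7-dione (as 19 with C2=O and C7=O) | CC1(C)O[C@H]2CC(=C)[C@@H]3[C@H](O[Si](CC)(CC)CC)[C@H](OCc4ccc(OC)cc4)C(=O)C(=O)[C@@]3(C)[C@H]2O1 | intermediate
21 | prop-2-yn-1-ol | C#CCO | starting material
22 | tert-butyl(diphenyl)(prop-2-yn-1-yloxy)silane | C#CCO[Si](c1ccccc1)(c1ccccc1)C(C)(C)C | intermediate
23 | (E)-[3-(tert-butyldiphenylsilyloxy)prop-1-enyl]zirconocene chloride (not isolated) | Cl[Zr](/C=C/CO[Si](c1ccccc1)(c1ccccc1)C(C)(C)C)(C1C=CC=C1)C1C=CC=C1 | intermediate
24 | (E)-tert-butyl[(3-iodoprop-2-en-1-yl)oxy]diphenylsilane | I/C=C/CO[Si](c1ccccc1)(c1ccccc1)C(C)(C)C | intermediate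
25 | (E)-3-(tert-butyldiphenylsilyloxy)prop-1-enyllithium (not isolated) | [Li]/C=C/CO[Si](c1ccccc1)(c1ccccc1)C(C)(C)C | intermediate
26 | (E)-3-(tert-butyldiphenylsilyloxy)prop-1-enylcerium dichloride (not isolated) | Cl[Ce](Cl)/C=C/CO[Si](c1ccccc1)(c1ccccc1)C(C)(C)C | intermediate
27 | trans-decalin 2-ketone with 7β-OH and 7α-[(E)-3-(TBDPS-oxy)prop-1-enyl]; other groups as 20 | CC1(C)O[C@H]2CC(=C)[C@@H]3[C@H](O[Si](CC)(CC)CC)[C@H](OCc4ccc(OC)cc4)[C@@](O)(/C=C/CO[Si](c5ccccc5)(c5ccccc5)C(C)(C)C)C(=O)[C@@]3(C)[C@H]2O1 | intermediate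
28 | vinylmagnesium bromide | C=C[Mg]Br | starting material
29 | vinylcerium dichloride (not isolated) | C=C[Ce](Cl)Cl | intermediate
30 | trans-decalin 2α,7β-diol with 2β-vinyl and 7α-[(E)-3-(TBDPS-oxy)prop-1-enyl] (both alkenyl groups equatorial); 8β-OPMB, 9β-OTES, 15β-CH3, 10α-H, 11=CH2, 13α,14α-acetonide | CC1(C)O[C@H]2CC(=C)[C@@H]3[C@H](O[Si](CC)(CC)CC)[C@H](OCc4ccc(OC)cc4)[C@@](O)(/C=C/CO[Si](c5ccccc5)(c5ccccc5)C(C)(C)C)[C@](O)(C=C)[C@@]3(C)[C@H]2O1 | intermediate
31 | dipotassium 2,7-dialkoxide of 30 (not isolated) | CC1(C)O[C@H]2CC(=C)[C@@H]3[C@H](O[Si](CC)(CC)CC)[C@H](OCc4ccc(OC)cc4)[C@@]([O-])(/C=C/CO[Si](c5ccccc5)(c5ccccc5)C(C)(C)C)[C@]([O-])(C=C)[C@@]3(C)[C@H]2O1.[K+].[K+] | intermediate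
32 | dipotassium bis-enolate of the ten-membered 2,7-dione (enolates C2=C3 and C6=C7, C5–CH2OTBDPS) (not isolated) | CC1(C)O[C@H]2CC(=C)[C@@H]3[C@H](O[Si](CC)(CC)CC)[C@H](OCc4ccc(OC)cc4)/C([O-])=C/[C@@H](CO[Si](c5ccccc5)(c5ccccc5)C(C)(C)C)C/C=C([O-])/[C@@]3(C)[C@H]2O1.[K+].[K+] | intermediate
33 | ten-membered 2,7-bis(trimethylsilyloxy)-2,6-diene (ring-E enol ethers C2=C3 and C6=C7, C4H2, C5H–CH2OTBDPS; 8β-OPMB, 9β-OTES; ring A as in 30) | CC1(C)O[C@H]2CC(=C)[C@@H]3[C@H](O[Si](CC)(CC)CC)[C@H](OCc4ccc(OC)cc4)/C(O[Si](C)(C)C)=C/[C@@H](CO[Si](c5ccccc5)(c5ccccc5)C(C)(C)C)C/C=C(O[Si](C)(C)C)/[C@@]3(C)[C@H]2O1 | intermediate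
34 | ten-membered (3Z,5E)-3,5-diene-2,7-dione (both ring double bonds ring-cis; C5–CH2OTBDPS, 8β-OPMB, 9β-OTES, 11=CH2, 13α,14α-acetonide) | CC1(C)O[C@H]2CC(=C)[C@@H]3[C@H](O[Si](CC)(CC)CC)[C@H](OCc4ccc(OC)cc4)C(=O)/C=C(CO[Si](c5ccccc5)(c5ccccc5)C(C)(C)C)\C=C/C(=O)[C@@]3(C)[C@H]2O1 | intermediate
35 | 9β,13α,14α-triol from 34 | O[C@H]1CC(=C)[C@@H]2[C@H](O)[C@H](OCc3ccc(OC)cc3)C(=O)/C=C(CO[Si](c4ccccc4)(c4ccccc4)C(C)(C)C)\C=C/C(=O)[C@@]2(C)[C@H]1O | intermediate
36 | 9β,13α,14α-triacetate of 35 | CC(=O)O[C@H]1CC(=C)[C@@H]2[C@H](OC(C)=O)[C@H](OCc3ccc(OC)cc3)C(=O)/C=C(CO[Si](c4ccccc4)(c4ccccc4)C(C)(C)C)\C=C/C(=O)[C@@]2(C)[C@H]1OC(C)=O | intermediate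
37 | (11R)-11,20-epoxide of 36 (epoxide oxygen α) | CC(=O)O[C@H]1C[C@]2(CO2)[C@@H]2[C@H](OC(C)=O)[C@H](OCc3ccc(OC)cc3)C(=O)/C=C(CO[Si](c4ccccc4)(c4ccccc4)C(C)(C)C)\C=C/C(=O)[C@@]2(C)[C@H]1OC(C)=O | intermediate
38 | 2β,7α-diol from 37 | CC(=O)O[C@H]1C[C@]2(CO2)[C@@H]2[C@H](OC(C)=O)[C@H](OCc3ccc(OC)cc3)[C@@H](O)/C=C(CO[Si](c4ccccc4)(c4ccccc4)C(C)(C)C)\C=C/[C@H](O)[C@@]2(C)[C@H]1OC(C)=O | intermediate
39 | (±)-2-bromopropanoic acid | CC(Br)C(=O)O | starting material
40 | 7-O-(2-bromopropanoyl) ester of 38 (2β-OH free; both configurations at CHBr) | CC(=O)O[C@H]1C[C@]2(CO2)[C@@H]2[C@H](OC(C)=O)[C@H](OCc3ccc(OC)cc3)[C@@H](OC(=O)C(C)Br)/C=C(CO[Si](c4ccccc4)(c4ccccc4)C(C)(C)C)\C=C/[C@H](O)[C@@]2(C)[C@H]1OC(C)=O | intermediate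
41 | 2β-acetate of 40 | CC(=O)O[C@H]1C[C@]2(CO2)[C@@H]2[C@H](OC(C)=O)[C@H](OCc3ccc(OC)cc3)[C@@H](OC(=O)C(C)Br)/C=C(CO[Si](c4ccccc4)(c4ccccc4)C(C)(C)C)\C=C/[C@H](OC(C)=O)[C@@]2(C)[C@H]1OC(C)=O | intermediate
42 | 8β-alcohol from 41 | CC(=O)O[C@H]1C[C@]2(CO2)[C@@H]2[C@H](OC(C)=O)[C@H](O)[C@@H](OC(=O)C(C)Br)/C=C(CO[Si](c3ccccc3)(c3ccccc3)C(C)(C)C)\C=C/[C@H](OC(C)=O)[C@@]2(C)[C@H]1OC(C)=O | intermediate
43 | 8-ketone from 42 | CC(=O)O[C@H]1C[C@]2(CO2)[C@@H]2[C@H](OC(C)=O)C(=O)[C@@H](OC(=O)C(C)Br)/C=C(CO[Si](c3ccccc3)(c3ccccc3)C(C)(C)C)\C=C/[C@H](OC(C)=O)[C@@]2(C)[C@H]1OC(C)=O | intermediate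
44 | samarium(III) enolate of the C7 propanoate of 43 (not isolated) | CC(=O)O[C@H]1C[C@]2(CO2)[C@@H]2[C@H](OC(C)=O)C(=O)[C@@H](OC(O[Sm](I)I)=CC)/C=C(CO[Si](c3ccccc3)(c3ccccc3)C(C)(C)C)\C=C/[C@H](OC(C)=O)[C@@]2(C)[C@H]1OC(C)=O | intermediate
45 | 16-O-tert-butyldiphenylsilyl ether of the target (lactone closed, 8α-OH, 17R) | CC(=O)O[C@H]1C[C@]2(CO2)[C@@H]2[C@H](OC(C)=O)[C@@]3(O)[C@H](/C=C(CO[Si](c4ccccc4)(c4ccccc4)C(C)(C)C)\C=C/[C@H](OC(C)=O)[C@@]2(C)[C@H]1OC(C)=O)OC(=O)[C@@H]3C | intermediate
46 | CNP0317528.1: (1S,2S,3Z,5E,7S,8S,9S,10S,11R,13S,14R,17R)-2,9,13,14-tetraacetoxy-11,20-epoxy-8,16-dihydroxybriara-3,5-diene 19,7-lactone | CC(=O)O[C@H]1C[C@]2(CO2)[C@@H]2[C@H](OC(C)=O)[C@@]3(O)[C@H](/C=C(CO)\C=C/[C@H](OC(C)=O)[C@@]2(C)[C@H]1OC(C)=O)OC(=O)[C@@H]3C | target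

**Step count and risks**

Total steps: 32. Longest linear sequence: 26 steps (from 1 through steps 1–5, 10–16 and 19–32).

Step 21 (ring expansion). What may go wrong: before it is silylated, the bis-enolate may equilibrate from C6 toward C8 and expel the C9 silyloxy group, or the dialkoxide may be consumed by base-induced cleavage faster than it rearranges. The fallback is the neutral, thermal variant, which sets out from 30. Both tertiary hydroxyls are silylated (TMSOTf, 2,6-lutidine, CH2Cl2, −78 to 0 °C) to the bis(trimethylsilyl) ether F1. F1 is then heated in degassed o-dichlorobenzene (about 200 °C, sealed tube, a trace of N,O-bis(trimethylsilyl)acetamide as acid scavenger). The siloxy-Cope rearrangement should deliver the bis-enol ether directly, so the route is rejoined at 33 without any free enolate.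

Step 22 (twofold dehydrogenation). What may go wrong: incomplete second β-hydride elimination, transannular C–C coupling of the two enol ethers at palladium, formation of ring-E double bonds that do not equilibrate, or valence isomerisation of the cis-dienone to a 2H-pyran. The fallback replaces palladium by selenium chemistry and sets out from 33. Phenylselenenyl chloride (2.2 equiv, CH2Cl2, −78 °C) should give the 3,6-bis(phenylselanyl)-2,7-dione F2. Oxidation (H2O2, pyridine, CH2Cl2, 0 °C) then triggers selenoxide syn-elimination, which can only run toward C4 and C5, and returns to 34.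

Step 10 (conjugate addition–aldol). What may go wrong: poor simple diastereoselection at C9, attack on the α face of C10, or acyl transfer and lactonisation of the aldolate. The fallback sets the C9 centre by ketone reduction instead of by the aldol and sets out from 6 and 11.
- The cuprate adduct is allowed to react as its plain lithium enolate with 11 (−78 °C, no titanium), giving the aldol as a mixture at C9, F3.
- Takai–Lombardo methylenation of the free hydroxy ketone gives F4.
- Dess–Martin oxidation gives the single C9 ketone F5, in which C10, now α to a ketone, can relax to the favoured equatorial arrangement.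
- Zn(BH4)2 (Et2O, −30 °C) reduces F5 under chelation between the ketone and the C8 PMB ether to the 8,9-anti alcohol F6.
- Silylation (TESOTf, 2,6-lutidine) returns to 16.

**Further compounds**

F1 | step 21 | 2,7-bis(trimethylsilyl) ether of 30 | CC1(C)O[C@H]2CC(=C)[C@@H]3[C@H](O[Si](CC)(CC)CC)[C@H](OCc4ccc(OC)cc4)[C@@](O[Si](C)(C)C)(/C=C/CO[Si](c5ccccc5)(c5ccccc5)C(C)(C)C)[C@](O[Si](C)(C)C)(C=C)[C@@]3(C)[C@H]2O1
F2 | step 22 | ten-membered 3,6-bis(phenylselanyl)-2,7-dione (C3 and C6 epimers) | CC1(C)O[C@H]2CC(=C)[C@@H]3[C@H](O[Si](CC)(CC)CC)[C@H](OCc4ccc(OC)cc4)C(=O)C([Se]c5ccccc5)[C@@H](CO[Si](c5ccccc5)(c5ccccc5)C(C)(C)C)CC([Se]c5ccccc5)C(=O)[C@@]3(C)[C@H]2O1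
F3 | step 10 | ring-A aldol as a mixture of C9 epimers (free 9-OH, C11 ketone) | CC1(C)O[C@H]2CC(=O)[C@H](C(O)[C@H](OCc3ccc(OC)cc3)COC(C)=O)[C@@](C)(C(=O)OC)[C@H]2O1
F4 | step 10 | 11(20)-methylene aldol as a mixture of C9 epimers | CC1(C)O[C@H]2CC(=C)[C@H](C(O)[C@H](OCc3ccc(OC)cc3)COC(C)=O)[C@@](C)(C(=O)OC)[C@H]2O1
F5 | step 10 | 11(20)-methylene C9 ketone | CC1(C)O[C@H]2CC(=C)[C@H](C(=O)[C@H](OCc3ccc(OC)cc3)COC(C)=O)[C@@](C)(C(=O)OC)[C@H]2O1
F6 | step 10 | (9S)-alcohol, the 9-OH analogue of 16 | CC1(C)O[C@H]2CC(=C)[C@H]([C@H](O)[C@H](OCc3ccc(OC)cc3)COC(C)=O)[C@@](C)(C(=O)OC)[C@H]2O1
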